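**Strategy.** Everything rests on opening ring B, the central 2,4,6-trihydroxyacetophenone, at two ring bonds: the bond from the carbon carrying the ring A arm to the C–OH carbon lying between it and the acetyl-bearing carbon, and the bond from the acetyl-bearing carbon to the C–OH carbon next to the ring C arm. The key step exploits the three alternating C–OH carbons and the acetyl carbon of ring B, which are the oxygenated carbons of a cyclised 3,5,7-trioxooctanoate. In one flask a β-keto ester dianion is acetoacetylated by diketene and closed on magnesium. The precursor is a methyl 3-oxopentanoate with the ring C benzyl arm on C2 and the ring A aryl on C5, outer phenols as benzyl ethers.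

Key step: step 10

Assumption: ring A is the outer ring whose butyryl group lies between two hydroxyls, ring B the central acetyl-bearing ring, ring C the outer ring whose butyryl group lies between hydroxyl and methoxy; the target is achiral, so only regiochemistry has to be controlled.

Design remarks:
- The outer phenols are carried as benzyl ethers. Hydrogenolysis frees them under neutral conditions; acetal-type ethers would release a formaldehyde equivalent beside free, strongly nucleophilic ring carbons and expose the bridged oligophenol to acid.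
- The precursor is assembled by a crossed Claisen condensation of two 3-arylpropanoic acid derivatives. This avoids 2,4,6-trialkoxybenzyl halides, which ionise and self-alkylate readily.
- The ester stays methyl so that it matches Mg(OMe)2 in methanol.
- In the triketo ester 13 the chain is numbered C1 (ester carbon) to C8 (terminal methyl).

Step 1
Reactants: 1 2-methylphloroglucinol
Product: 2 2,4,6-trihydroxy-3-methylbenzaldehyde
Conditions: POCl3, DMF, EtOAc, 0 °C to rt; then H2O, 60 °C
Reagents that add atoms: N,N-dimethylformamide CN(C)C=O; water O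
Why: Vilsmeier–Haack formylation of a highly activated triol whose two free ring carbons are equivalent by symmetry, so one equivalent of the chloroiminium reagent should give a single mono-aldehyde because the iminium salt deactivates the ring towards a second attack.

Step 2
Reactants: 2 2,4,6-trihydroxy-3-methylbenzaldehyde
Product: 3 4,6-bis(benzyloxy)-2-hydroxy-3-methylbenzaldehyde
Conditions: BnBr (2.1 equiv), K2CO3, DMF, 0 °C to rt
Reagents that add atoms: benzyl bromide BrCc1ccccc1
Why: Williamson etherification under substrate control, in which the para hydroxyl (most acidic, not hydrogen-bonded) reacts first and, of the two chelated ortho hydroxyls, the one wedged between formyl and methyl is the more hindered and should remain free.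

Step 3
Reactants: 3 4,6-bis(benzyloxy)-2-hydroxy-3-methylbenzaldehyde
Product: 4 4,6-bis(benzyloxy)-2-methoxy-3-methylbenzaldehyde
Conditions: Me2SO4, K2CO3, acetone, reflux
Reagents that add atoms: dimethyl sulfate COS(=O)(=O)OC
Why: Williamson O-methylation of the one remaining, chelated phenol, which needs heat but faces no competing acidic site.

Step 4
Reactants: 4 4,6-bis(benzyloxy)-2-methoxy-3-methylbenzaldehyde
Product: 5 3-[4,6-bis(benzyloxy)-2-methoxy-3-methylphenyl]propanoic acid
Conditions: Meldrum's acid, HCO2H/Et3N (5:2), 95 °C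
Reagents that add atoms: Meldrum's acid (2,2-dimethyl-1,3-dioxane-4,6-dione) CC1(C)OC(=O)CC(=O)O1
Why: One-pot reductive Knoevenagel condensation, in which the arylidene Meldrum's acid is reduced by formate hydride transfer and then hydrolysed and decarboxylated to the arylpropanoic acid without any benzylic halide and without hydrogenolysis conditions.

Step 5
Reactants: 2 2,4,6-trihydroxy-3-methylbenzaldehyde
Product: 6 2,6-dihydroxy-4-methoxy-3-methylbenzaldehyde
Conditions: Me2SO4 (1.0 equiv), K2CO3 (1.0 equiv), acetone, rt
Reagents that add atoms: dimethyl sulfate COS(=O)(=O)OC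
Why: Selective Williamson O-methylation of the para hydroxyl, the only one not tied to the formyl oxygen by a hydrogen bond and the most acidic as a vinylogous acid, with a hard methylating agent to favour O- over C-alkylation.

Step 6
Reactants: 6 2,6-dihydroxy-4-methoxy-3-methylbenzaldehyde
Product: 7 2,6-bis(benzyloxy)-4-methoxy-3-methylbenzaldehyde
Conditions: BnBr (2.5 equiv), K2CO3, KI (cat.), DMF, 60 °C
Reagents that add atoms: benzyl bromide BrCc1ccccc1
Why: Exhaustive Williamson benzylation of both chelated ortho phenols, for which excess halide and heat in a dipolar aprotic solvent should suffice.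

Step 7
Reactants: 7 2,6-bis(benzyloxy)-4-methoxy-3-methylbenzaldehyde
Product: 8 methyl (2E)-3-[2,6-bis(benzyloxy)-4-methoxy-3-methylphenyl]prop-2-enoate
Conditions: (MeO)2P(O)CH2CO2Me, NaH, THF, 0 to 50 °C
Reagents that add atoms: trimethyl phosphonoacetate COC(=O)CP(=O)(OC)OC
Why: Horner–Wadsworth–Emmons olefination with a small, reactive phosphonate anion that should still reach the hindered aldehyde and give the E ester, whose geometry is irrelevant because the double bond is reduced next.

Step 8
Reactants: 8 methyl (2E)-3-[2,6-bis(benzyloxy)-4-methoxy-3-methylphenyl]prop-2-enoate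
Product: 9 methyl 3-[2,6-bis(benzyloxy)-4-methoxy-3-methylphenyl]propanoate
Conditions: NaBH4, NiCl2·6H2O (0.2 equiv), MeOH/THF, 0 °C
Reagents that add atoms: none
Why: Conjugate reduction of the cinnamate by NaBH4 with catalytic NiCl2, a method that saturates the C=C bond while leaving the ester and the aryl benzyl ethers intact.

Step 9
Reactants: 5 3-[4,6-bis(benzyloxy)-2-methoxy-3-methylphenyl]propanoic acid; 9 methyl 3-[2,6-bis(benzyloxy)-4-methoxy-3-methylphenyl]propanoate
Product: 11 methyl 5-[4,6-bis(benzyloxy)-2-methoxy-3-methylphenyl]-2-{[2,6-bis(benzyloxy)-4-methoxy-3-methylphenyl]methyl}-3-oxopentanoate (racemic), via acyl imidazolide 10 (not isolated)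
Conditions: 5, CDI, THF, rt; separately 9, LiN(SiMe3)2 (2.2 equiv), THF, −78 °C; combine, −78 to −20 °C; aq. NH4Cl
Reagents that add atoms: none
Why: Crossed Claisen condensation by C-acylation of the preformed lithium enolate of 9 with the acyl imidazolide of 5, the second equivalent of base taking up the acidic proton of the β-keto ester, and the new C2 stereocentre forming as a racemate that is later destroyed by aromatisation.

Step 10
Reactants: 11 methyl 5-[4,6-bis(benzyloxy)-2-methoxy-3-methylphenyl]-2-{[2,6-bis(benzyloxy)-4-methoxy-3-methylphenyl]methyl}-3-oxopentanoate (racemic); 12 diketene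
Product: 14 1-[3-{[4,6-bis(benzyloxy)-2-methoxy-3-methylphenyl]methyl}-5-{[2,6-bis(benzyloxy)-4-methoxy-3-methylphenyl]methyl}-2,4,6-trihydroxyphenyl]ethan-1-one, via triketo ester 13 (not isolated)
Conditions: LiN(iPr)2 (2.2 equiv), THF, −78 to 0 °C; 12 (1.2 equiv), −78 °C; then Mg(OMe)2, MeOH, −78 to 60 °C; cold 1 M HCl work-up
Reagents that add atoms: none
Why: Proposed new method: two equivalents of amide base should convert 11 into its α,γ-dianion, whose more basic γ-carbanion adds to the strained lactone carbonyl of 12 and opens it by acyl–oxygen cleavage; the enolate set free is quenched by the new acidic C–H of the chain itself, so 13 should form without further base. The closest known reactions are the γ-acylation of β-keto ester dianions by esters or N-methoxy-N-methylamides, the C-acetoacetylation of stabilised enolates by diketene, and the Mg(OMe)2-mediated Claisen cyclisation of 3,5,7-triketo esters to acylphloroglucinols; only their combination in one flask on a dianion is new. Mg(OMe)2 then chelates 13, the C6 methylene between the C5 and C7 carbonyls attacks the ester carbon C1 in a 6-exo-trig Claisen (Dieckmann-type) closure, methoxide leaves and the cyclic trione tautomerises to ring B with its acetyl group in place. No stereocentre is created, and the epimerisable centres C2 and C4 of 13 become aromatic carbons. The step needs carbon- over oxygen-acylation at the γ-position and Claisen over aldol closure: the first rests on the carbanion character of the γ-site, the second on magnesium chelation and on the fact that attack of C2 on the C7 ketone would give a quaternary carbon that cannot aromatise, while any 4-hydroxy-2-pyranone formed by lactonisation should be reopened by methoxide and funnelled to the same phenol.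

Step 11
Reactants: 14 1-[3-{[4,6-bis(benzyloxy)-2-methoxy-3-methylphenyl]methyl}-5-{[2,6-bis(benzyloxy)-4-methoxy-3-methylphenyl]methyl}-2,4,6-trihydroxyphenyl]ethan-1-one
Product: 15 1-[3-[(4,6-dihydroxy-2-methoxy-3-methylphenyl)methyl]-5-[(2,6-dihydroxy-4-methoxy-3-methylphenyl)methyl]-2,4,6-trihydroxyphenyl]ethan-1-one
Conditions: H2 (1 atm), Pd/C, EtOAc/MeOH, rt; filtered and concentrated under Ar, used at once
Reagents that add atoms: none
Why: Catalytic hydrogenolysis of the four aryl benzyl ethers under neutral conditions, which should leave the chelated aryl ketone, the aryl methyl ethers and the diarylmethane C–C bonds untouched.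

Step 12
Reactants: 15 1-[3-[(4,6-dihydroxy-2-methoxy-3-methylphenyl)methyl]-5-[(2,6-dihydroxy-4-methoxy-3-methylphenyl)methyl]-2,4,6-trihydroxyphenyl]ethan-1-one
Product: 17 CNP0184345.0, via bis-ketimine 16 (not isolated)
Conditions: PrCN, ZnCl2, HCl (g), Et2O, 0 °C to rt; then H2O, 90 °C
Reagents that add atoms: butyronitrile CCCC#N; water O
Why: Twofold Houben–Hoesch acylation, in which each outer ring is a phloroglucinol monomethyl ether with exactly one unsubstituted carbon and ring B has none, so the nitrilium electrophile can enter only at the two required positions, C-selectively and without cleaving the methyl ethers, before the ketiminium salts are hydrolysed to the butyryl ketones.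

**Compound list**

1 | 2-methylphloroglucinol (2-methylbenzene-1,3,5-triol) | Cc1c(O)cc(O)cc1O | starting material
2 | 2,4,6-trihydroxy-3-methylbenzaldehyde | O=Cc1c(O)c(C)c(O)cc1O | intermediate
3 | 4,6-bis(benzyloxy)-2-hydroxy-3-methylbenzaldehyde | O=Cc1c(O)c(C)c(OCc2ccccc2)cc1OCc1ccccc1 | intermediate
4 | 4,6-bis(benzyloxy)-2-methoxy-3-methylbenzaldehyde | O=Cc1c(OC)c(C)c(OCc2ccccc2)cc1OCc1ccccc1 | intermediate
5 | 3-[4,6-bis(benzyloxy)-2-methoxy-3-methylphenyl]propanoic acid (ring A arm) | OC(=O)CCc1c(OC)c(C)c(OCc2ccccc2)cc1OCc1ccccc1 | intermediate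
6 | 2,6-dihydroxy-4-methoxy-3-methylbenzaldehyde | O=Cc1c(O)c(C)c(OC)cc1O | intermediate
7 | 2,6-bis(benzyloxy)-4-methoxy-3-methylbenzaldehyde | O=Cc1c(OCc2ccccc2)c(C)c(OC)cc1OCc1ccccc1 | intermediate
8 | methyl (2E)-3-[2,6-bis(benzyloxy)-4-methoxy-3-methylphenyl]prop-2-enoate | COC(=O)/C=C/c1c(OCc2ccccc2)c(C)c(OC)cc1OCc1ccccc1 | intermediate
9 | methyl 3-[2,6-bis(benzyloxy)-4-methoxy-3-methylphenyl]propanoate (ring C arm) | COC(=O)CCc1c(OCc2ccccc2)c(C)c(OC)cc1OCc1ccccc1 | intermediate
10 | 1-{3-[4,6-bis(benzyloxy)-2-methoxy-3-methylphenyl]propanoyl}-1H-imidazole (acyl imidazolide, formed in the flask) | O=C(CCc1c(OC)c(C)c(OCc2ccccc2)cc1OCc1ccccc1)n1ccnc1 | intermediate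
11 | methyl 5-[4,6-bis(benzyloxy)-2-methoxy-3-methylphenyl]-2-{[2,6-bis(benzyloxy)-4-methoxy-3-methylphenyl]methyl}-3-oxopentanoate (racemic; key-step precursor) | COC(=O)C(Cc1c(OCc2ccccc2)c(C)c(OC)cc1OCc1ccccc1)C(=O)CCc1c(OC)c(C)c(OCc2ccccc2)cc1OCc1ccccc1 | intermediate
12 | diketene (4-methylideneoxetan-2-one) | C=C1CC(=O)O1 | starting material
13 | methyl 4-{[4,6-bis(benzyloxy)-2-methoxy-3-methylphenyl]methyl}-2-{[2,6-bis(benzyloxy)-4-methoxy-3-methylphenyl]methyl}-3,5,7-trioxooctanoate (mixture of diastereomers and enol forms, formed in the flask) | COC(=O)C(Cc1c(OCc2ccccc2)c(C)c(OC)cc1OCc1ccccc1)C(=O)C(Cc1c(OC)c(C)c(OCc2ccccc2)cc1OCc1ccccc1)C(=O)CC(C)=O | intermediate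
14 | 1-[3-{[4,6-bis(benzyloxy)-2-methoxy-3-methylphenyl]methyl}-5-{[2,6-bis(benzyloxy)-4-methoxy-3-methylphenyl]methyl}-2,4,6-trihydroxyphenyl]ethan-1-one (key-step product) | CC(=O)c1c(O)c(Cc2c(OC)c(C)c(OCc3ccccc3)cc2OCc2ccccc2)c(O)c(Cc2c(OCc3ccccc3)c(C)c(OC)cc2OCc2ccccc2)c1O | intermediate
15 | 1-[3-[(4,6-dihydroxy-2-methoxy-3-methylphenyl)methyl]-5-[(2,6-dihydroxy-4-methoxy-3-methylphenyl)methyl]-2,4,6-trihydroxyphenyl]ethan-1-one | CC(=O)c1c(O)c(Cc2c(OC)c(C)c(O)cc2O)c(O)c(Cc2c(O)c(C)c(OC)cc2O)c1O | intermediate
16 | 1-[3-{[3-(butanimidoyl)-2,4-dihydroxy-6-methoxy-5-methylphenyl]methyl}-5-{[3-(butanimidoyl)-2,6-dihydroxy-4-methoxy-5-methylphenyl]methyl}-2,4,6-trihydroxyphenyl]ethan-1-one (bis-ketimine, present as its dihydrochloride in the flask) | CC(=O)c1c(O)c(Cc2c(OC)c(C)c(O)c(C(=N)CCC)c2O)c(O)c(Cc2c(O)c(C)c(OC)c(C(=N)CCC)c2O)c1O | intermediate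
17 | CNP0184345.0: 1-[3-[(3-butanoyl-2,4-dihydroxy-6-methoxy-5-methylphenyl)methyl]-5-[(3-butanoyl-2,6-dihydroxy-4-methoxy-5-methylphenyl)methyl]-2,4,6-trihydroxyphenyl]ethan-1-one | CCCC(=O)c1c(O)c(C)c(OC)c(Cc2c(O)c(Cc3c(O)c(C)c(OC)c(C(=O)CCC)c3O)c(O)c(C(C)=O)c2O)c1O | target

**Totals.** Total step count: 12. Longest linear sequence: 9 steps (steps 1, 5, 6, 7, 8, 9, 10, 11, 12).

**Steps most likely to fail**

1. Step 10 (the only step beyond known chemistry). Proton transfer from diketene to the dianion, or base-induced oligomerisation of diketene, may outrun addition to the lactone carbonyl. The open triketo ester may also lose an acyl group by retro-Claisen cleavage before it cyclises. The fallback sets out from 11 and returns at 13 and then 14, in three separate operations of known type. The dianion of 11 (LiN(iPr)2, THF) would be acylated at the γ-carbon by the reagent N-methoxy-N-methyl-2-(2-methyl-1,3-dioxolan-2-yl)acetamide, whose chelated tetrahedral adduct should persist until work-up. This should give methyl 4-{[4,6-bis(benzyloxy)-2-methoxy-3-methylphenyl]methyl}-2-{[2,6-bis(benzyloxy)-4-methoxy-3-methylphenyl]methyl}-6-(2-methyl-1,3-dioxolan-2-yl)-3,5-dioxohexanoate F1. Aqueous acid (1 M HCl, THF) would remove the dioxolane and give 13, now isolated. Mg(OMe)2 in methanol would then close 13 to 14.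

2. Step 12. Ipso-protonation of the electron-rich, not yet acylated outer rings may cleave and redistribute the diarylmethane bridges. The heptaphenol may oxidise in air, and the reaction may stop after the first acylation if the mono-ketiminium salt precipitates. The fallback sets out from 14 and returns at 17; it reverses the order, so that acylation precedes deprotection and the free non-acylated oligophenol is never formed. Acetylation of the three ring B phenols (Ac2O, pyridine, DMAP) should give the ring B tri-O-acetate of 14 F2, in which ring B is electron-poor and the bridges are no longer acid-labile. Friedel–Crafts acylation of the single free carbon of each trialkoxy-activated outer ring with butanoic acid and trifluoroacetic anhydride in CH2Cl2 (mixed anhydride) should give the bis-butanoyl triacetate F3. K2CO3 in methanol would remove the acetates and give the tetra-O-benzyl ether of the target F4. Hydrogenolysis (H2, Pd/C) would then deliver 17 as the final, neutral step.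

3. Step 4. Hydride transfer from formate to the push–pull stabilised, doubly ortho-substituted arylidene Meldrum's acid may be too slow, so that the sequence stalls at the condensation stage or reverts to the aldehyde. The fallback sets out from 4 and returns at 5, repeating the operations already used in steps 7 and 8. Horner–Wadsworth–Emmons olefination with trimethyl phosphonoacetate and NaH should give methyl (2E)-3-[4,6-bis(benzyloxy)-2-methoxy-3-methylphenyl]prop-2-enoate F5. Reduction with NaBH4 and catalytic NiCl2·6H2O should give methyl 3-[4,6-bis(benzyloxy)-2-methoxy-3-methylphenyl]propanoate F6. Saponification (LiOH, THF/H2O) would give 5.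

**Further compounds**

F1 | step 10 | methyl 4-{[4,6-bis(benzyloxy)-2-methoxy-3-methylphenyl]methyl}-2-{[2,6-bis(benzyloxy)-4-methoxy-3-methylphenyl]methyl}-6-(2-methyl-1,3-dioxolan-2-yl)-3,5-dioxohexanoate | COC(=O)C(Cc1c(OCc2ccccc2)c(C)c(OC)cc1OCc1ccccc1)C(=O)C(Cc1c(OC)c(C)c(OCc2ccccc2)cc1OCc1ccccc1)C(=O)CC1(C)OCCO1
F2 | step 12 | 2-acetyl-4-{[4,6-bis(benzyloxy)-2-methoxy-3-methylphenyl]methyl}-6-{[2,6-bis(benzyloxy)-4-methoxy-3-methylphenyl]methyl}benzene-1,3,5-triyl triacetate | CC(=O)c1c(OC(C)=O)c(Cc2c(OC)c(C)c(OCc3ccccc3)cc2OCc2ccccc2)c(OC(C)=O)c(Cc2c(OCc3ccccc3)c(C)c(OC)cc2OCc2ccccc2)c1OC(C)=O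
F3 | step 12 | 2-acetyl-4-{[2,4-bis(benzyloxy)-3-butanoyl-6-methoxy-5-methylphenyl]methyl}-6-{[2,6-bis(benzyloxy)-3-butanoyl-4-methoxy-5-methylphenyl]methyl}benzene-1,3,5-triyl triacetate | CC(=O)c1c(OC(C)=O)c(Cc2c(OC)c(C)c(OCc3ccccc3)c(C(=O)CCC)c2OCc2ccccc2)c(OC(C)=O)c(Cc2c(OCc3ccccc3)c(C)c(OC)c(C(=O)CCC)c2OCc2ccccc2)c1OC(C)=O
F4 | step 12 | 1-[3-{[2,4-bis(benzyloxy)-3-butanoyl-6-methoxy-5-methylphenyl]methyl}-5-{[2,6-bis(benzyloxy)-3-butanoyl-4-methoxy-5-methylphenyl]methyl}-2,4,6-trihydroxyphenyl]ethan-1-one | CC(=O)c1c(O)c(Cc2c(OC)c(C)c(OCc3ccccc3)c(C(=O)CCC)c2OCc2ccccc2)c(O)c(Cc2c(OCc3ccccc3)c(C)c(OC)c(C(=O)CCC)c2OCc2ccccc2)c1O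
F5 | step 4 | methyl (2E)-3-[4,6-bis(benzyloxy)-2-methoxy-3-methylphenyl]prop-2-enoate | COC(=O)/C=C/c1c(OC)c(C)c(OCc2ccccc2)cc1OCc1ccccc1
F6 | step 4 | methyl 3-[4,6-bis(benzyloxy)-2-methoxy-3-methylphenyl]propanoate | COC(=O)CCc1c(OC)c(C)c(OCc2ccccc2)cc1OCc1ccccc1
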